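A direct plan would join two kaempferol-derived halves in a (3+2) annulation. Kaempferol ether A1, with only its 7-OH free, would add through C-8 to C-2 of quinone methide A2 (the ring-expanded, dehydrated form of an oxidised flavonol), and O-7 would then close the hemiketal at C-3. Its weakest steps would be:
- the liberation of the single 7-OH of kaempferol, which would cost several protecting-group operations without adding complexity;
- the generation of A2, whose hemiketal and triketone tautomers could react at C-3 or self-condense;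
- the intermolecular attack of C-8 on C-2, which would have to beat C-6 and oxygen attack and set the fully substituted C-2 under catalyst control in the same event.

The route rests on a 1,2-shift of ring B. Ring C of the target shows a fully substituted C-2 (O-1, ring B, C-8'') next to C-3 at ketone level, the retron of a semipinacol rearrangement. C-2 is therefore made by moving the 4-oxyphenyl ring from C-3 to C-2 of an isoflavonoid-type lactol whose C-3 carbinol was set earlier on a simple 3-aryl-4-hydroxycoumarin. One operation forms the C-2–C-1' bond, the quaternary stereocentre and the 3,4-dione; global hydrogenolysis then lets O-7'' close the hemiketal. Both flavonoid units carry uniform benzyl protection, so no single hydroxyl is liberated, no quinone methide is needed, and no fragment union has to be stereocontrolled.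

Key step: step 8

Assumption: in step 4 the ligand enantiomer is taken to be the one exposing the face of the nickel enolate that gives (3R)-6.

Step 1
Reactants: 1 phloroglucinol; 2 4-hydroxyphenylacetic acid
Product: 3 1-(2,4,6-trihydroxyphenyl)-2-(4-hydroxyphenyl)ethan-1-one
Conditions: BF3·OEt2 (neat), 85 °C; then aq NaOAc
Reagents that add atoms: none
Why: Friedel–Crafts C-acylation of the symmetrical, highly nucleophilic phloroglucinol by the BF3-activated acid; the three ring positions are equivalent and no stereocentre is formed.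

Step 2
Reactants: 3 1-(2,4,6-trihydroxyphenyl)-2-(4-hydroxyphenyl)ethan-1-one
Product: 4 1-[2,4-bis(benzyloxy)-6-hydroxyphenyl]-2-[4-(benzyloxy)phenyl]ethan-1-one
Conditions: BnBr (3.1 equiv), K2CO3, acetone, reflux
Reagents that add atoms: benzyl bromide, BrCc1ccccc1
Why: Williamson etherification with a weak base takes three phenols, while the second ortho-hydroxyl, hydrogen-bonded to the ketone once its twin is benzylated, stays free; no stereocentre is formed.

Step 3
Reactants: 4 1-[2,4-bis(benzyloxy)-6-hydroxyphenyl]-2-[4-(benzyloxy)phenyl]ethan-1-one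
Product: 5 5,7-bis(benzyloxy)-3-[4-(benzyloxy)phenyl]-4-hydroxy-2H-chromen-2-one
Conditions: (EtO)2CO, NaH, toluene, 100 °C; then aq HCl
Reagents that add atoms: diethyl carbonate, CCOC(=O)OCC
Why: O-acylation of the phenoxide by the carbonate and intramolecular Claisen condensation of the benzylic ketone enolate, the classical passage from 2-hydroxydeoxybenzoins to 3-aryl-4-hydroxycoumarins; no stereocentre is formed.

Step 4
Reactants: 5 5,7-bis(benzyloxy)-3-[4-(benzyloxy)phenyl]-4-hydroxy-2H-chromen-2-one
Product: 6 (3R)-5,7-bis(benzyloxy)-3-[4-(benzyloxy)phenyl]-3-hydroxychromane-2,4-dione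
Conditions: Ni(ClO4)2·6H2O (10 mol %), 4,6-dibenzofurandiyl-2,2'-bis(4-phenyloxazoline) (11 mol %, the antipode that gives 3R), 3-phenyl-2-(phenylsulfonyl)oxaziridine (1.2 equiv), 4 Å MS, CH2Cl2, rt
Reagents that add atoms: 3-phenyl-2-(phenylsulfonyl)oxaziridine, O=S(=O)(c1ccccc1)N1OC1c1ccccc1
Why: Chiral-Lewis-acid-catalysed electrophilic α-hydroxylation of a cyclic 1,3-dicarbonyl compound: the enol binds divalent nickel through both carbonyl oxygens and the bis(oxazoline) ligand leaves one face of C-3 open to the oxaziridine, which sets the (3R) carbinol.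

Step 5
Reactants: 7 kaempferol
Product: 8 3,5,7-tris(benzyloxy)-2-[4-(benzyloxy)phenyl]-4H-chromen-4-one
Conditions: BnBr (6 equiv), K2CO3, DMF, 70 °C
Reagents that add atoms: benzyl bromide, BrCc1ccccc1
Why: Exhaustive Williamson benzylation, with DMF and heat to force the chelated 5-OH; all four hydroxyls are treated alike and no stereocentre is formed.

Step 6
Reactants: 8 3,5,7-tris(benzyloxy)-2-[4-(benzyloxy)phenyl]-4H-chromen-4-one
Product: 9 3,5,7-tris(benzyloxy)-2-[4-(benzyloxy)phenyl]-8-iodo-4H-chromen-4-one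
Conditions: NIS (1.1 equiv), CF3CO2H (cat.), CH2Cl2–MeCN, 0 °C to rt
Reagents that add atoms: N-iodosuccinimide, O=C1CCC(=O)N1I
Why: Electrophilic aromatic iodination; in 5,7-dialkoxyflavones the electrophile enters C-8, between O-7 and the ring oxygen, once the 5-oxygen is alkylated, and ring B is deactivated by the chromone.

Step 7
Reactants: 9 3,5,7-tris(benzyloxy)-2-[4-(benzyloxy)phenyl]-8-iodo-4H-chromen-4-one; 6 (3R)-5,7-bis(benzyloxy)-3-[4-(benzyloxy)phenyl]-3-hydroxychromane-2,4-dione
Product: 11 (3R)-5,7-bis(benzyloxy)-3-[4-(benzyloxy)phenyl]-2,3-dihydroxy-2-[3,5,7-tris(benzyloxy)-2-(4-benzyloxyphenyl)-4-oxo-4H-chromen-8-yl]chroman-4-one (lactol; C-2 epimers), via arylmagnesium chloride 10 (not isolated)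
Conditions: 9, i-PrMgCl·LiCl (1.1 equiv), THF, −40 °C; then 6 pre-mixed with i-PrMgCl·LiCl (1.0 equiv) at −78 °C, −78 to −20 °C; aq NH4Cl
Reagents that add atoms: none
Why: Iodine–magnesium exchange, then Grignard addition to the lactone carbonyl, an activated aryl ester that is more electrophilic than the C-4 ketone (a vinylogous carbonate shielded by the peri 5-benzyloxy group), gives the lactol on work-up; C-3 is untouched and C-2 forms as an epimer mixture that is erased in step 8.

Step 8
Reactants: 11 (3R)-lactol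
Product: 13 (2R)-5,7-bis(benzyloxy)-2-[4-(benzyloxy)phenyl]-2-[3,5,7-tris(benzyloxy)-2-(4-benzyloxyphenyl)-4-oxo-4H-chromen-8-yl]chromane-3,4-dione, via oxocarbenium ion 12 (not isolated)
Conditions: BF3·OEt2 (0.3 equiv), 4 Å MS, CH2Cl2, −40 to 0 °C; Et3N
Reagents that add atoms: none
Why: Proposed new method: the Lewis acid ionises the lactol hydroxyl of 11 to the ring C oxocarbenium ion 12 (C-2 is stabilised by O-1 and the electron-rich kaempferol ring, whereas C-3 is flanked by the C-4 carbonyl and does not ionise), and ring B, held pseudo-axial on the C-3 carbinol, shifts with its bonding pair to C-2 while the C-3 hydroxyl collapses to the ketone; the sieves take up the water so that the shift is not reversed. The closest known reaction types are the oxonium-ion-initiated pinacol rearrangement of carbinols next to cyclic oxocarbenium ions, the Meinwald rearrangement of tetrasubstituted aryl epoxides with transfer of configuration to an α-quaternary ketone, and the 1,2-aryl shift of flavonoid biosynthesis run in the opposite direction (C-3 to C-2). No ring is closed here: ring C is kept, and the dihydrofuran ring follows in step 9 by 5-exo-trig hemiketalisation. C-2 is controlled by the C-3 carbinol alone: ring B can only cross on the face on which it already sits, so (3R) gives (2R) from either lactol epimer, while C-3 itself becomes trigonal. The step needs aryl over acyl migration, which is secured because the exocyclic C-3–aryl bond can align with the empty orbital at C-2 whereas the endocyclic C-3–C-4 bond lies near its nodal plane, and because the 4-benzyloxyphenyl group bridges as a phenonium ion. It also needs the cyclic cation to outrun the ring-opened hydroxy diketone, which the aprotic medium and the low temperature favour.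

Step 9
Reactants: 13 (2R)-dione
Product: 15 target CNP0314633.1 (2R,3S), via heptaphenol dione 14 (not isolated)
Conditions: H2 (1 atm), 10% Pd/C, THF–EtOAc, rt
Reagents that add atoms: none
Why: Neutral heterogeneous hydrogenolysis cleaves the seven benzyl ethers, the freed 7''-OH adds 5-exo-trig to the C-3 ketone, and because the five-membered ring can only be cis-fused to ring C, (2R) dictates (3S); the fully substituted C-2–O-1 ether is shielded from the catalyst and no base is present to open it.

Compound list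
1 | phloroglucinol | Oc1cc(O)cc(O)c1 | starting material
2 | 4-hydroxyphenylacetic acid | OC(=O)Cc1ccc(O)cc1 | starting material
3 | 1-(2,4,6-trihydroxyphenyl)-2-(4-hydroxyphenyl)ethan-1-one | O=C(Cc1ccc(O)cc1)c1c(O)cc(O)cc1O | intermediate
4 | 1-[2,4-bis(benzyloxy)-6-hydroxyphenyl]-2-[4-(benzyloxy)phenyl]ethan-1-one | O=C(Cc1ccc(OCc2ccccc2)cc1)c1c(O)cc(OCc2ccccc2)cc1OCc1ccccc1 | intermediate
5 | 5,7-bis(benzyloxy)-3-[4-(benzyloxy)phenyl]-4-hydroxy-2H-chromen-2-one | O=c1oc2cc(OCc3ccccc3)cc(OCc3ccccc3)c2c(O)c1-c1ccc(OCc2ccccc2)cc1 | intermediate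
6 | (3R)-5,7-bis(benzyloxy)-3-[4-(benzyloxy)phenyl]-3-hydroxychromane-2,4-dione | O=C1Oc2cc(OCc3ccccc3)cc(OCc3ccccc3)c2C(=O)[C@]1(O)c1ccc(OCc2ccccc2)cc1 | intermediate
7 | kaempferol | O=c1c(O)c(-c2ccc(O)cc2)oc2cc(O)cc(O)c12 | starting material
8 | 3,5,7-tris(benzyloxy)-2-[4-(benzyloxy)phenyl]-4H-chromen-4-one | O=c1c(OCc2ccccc2)c(-c2ccc(OCc3ccccc3)cc2)oc2cc(OCc3ccccc3)cc(OCc3ccccc3)c12 | intermediate
9 | 3,5,7-tris(benzyloxy)-2-[4-(benzyloxy)phenyl]-8-iodo-4H-chromen-4-one | O=c1c(OCc2ccccc2)c(-c2ccc(OCc3ccccc3)cc2)oc2c(I)c(OCc3ccccc3)cc(OCc3ccccc3)c12 | intermediate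
10 | [3,5,7-tris(benzyloxy)-2-(4-benzyloxyphenyl)-4-oxo-4H-chromen-8-yl]magnesium chloride (not isolated) | O=c1c(OCc2ccccc2)c(-c2ccc(OCc3ccccc3)cc2)oc2c([Mg]Cl)c(OCc3ccccc3)cc(OCc3ccccc3)c12 | intermediate
11 | (3R)-5,7-bis(benzyloxy)-3-[4-(benzyloxy)phenyl]-2,3-dihydroxy-2-[3,5,7-tris(benzyloxy)-2-(4-benzyloxyphenyl)-4-oxo-4H-chromen-8-yl]chroman-4-one (lactol, C-2 epimers) | O=C1c2c(OCc3ccccc3)cc(OCc3ccccc3)cc2OC(O)(c2c(OCc3ccccc3)cc(OCc3ccccc3)c3c(=O)c(OCc4ccccc4)c(-c4ccc(OCc5ccccc5)cc4)oc23)[C@@]1(O)c1ccc(OCc2ccccc2)cc1 | intermediate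
12 | ring C oxocarbenium ion from 11, C-3 configuration unchanged (not isolated) | O=C1c2c(OCc3ccccc3)cc(OCc3ccccc3)cc2[O+]=C(c2c(OCc3ccccc3)cc(OCc3ccccc3)c3c(=O)c(OCc4ccccc4)c(-c4ccc(OCc5ccccc5)cc4)oc23)[C@@]1(O)c1ccc(OCc2ccccc2)cc1 | intermediate
13 | (2R)-5,7-bis(benzyloxy)-2-[4-(benzyloxy)phenyl]-2-[3,5,7-tris(benzyloxy)-2-(4-benzyloxyphenyl)-4-oxo-4H-chromen-8-yl]chromane-3,4-dione | O=C1c2c(OCc3ccccc3)cc(OCc3ccccc3)cc2O[C@](c2ccc(OCc3ccccc3)cc2)(c2c(OCc3ccccc3)cc(OCc3ccccc3)c3c(=O)c(OCc4ccccc4)c(-c4ccc(OCc5ccccc5)cc4)oc23)C1=O | intermediate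
14 | (2R)-5,7-dihydroxy-2-(4-hydroxyphenyl)-2-[3,5,7-trihydroxy-2-(4-hydroxyphenyl)-4-oxo-4H-chromen-8-yl]chromane-3,4-dione (not isolated) | O=C1c2c(O)cc(O)cc2O[C@](c2ccc(O)cc2)(c2c(O)cc(O)c3c(=O)c(O)c(-c4ccc(O)cc4)oc23)C1=O | intermediate
15 | CNP0314633.1, (2R,3S): cis-fused hemiketal between C-2/C-3 of the chromanone unit and C-8''/O-7'' of the kaempferol unit | O=C1c2c(O)cc(O)cc2O[C@]2(c3ccc(O)cc3)c3c(cc(O)c4c(=O)c(O)c(-c5ccc(O)cc5)oc34)O[C@]12O | target

Total step count: 9. Longest linear sequence: 7 (steps 1–4, then 7–9); the kaempferol branch (steps 5 and 6) joins at step 7.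

Steps most likely to fail

Step 8 (rearrangement). The acyl carbon C-4 may migrate instead of ring B (ring contraction), or the cation may leak through the ring-opened hydroxy diketone with erosion of configuration. The fallback uses known chemistry and runs from 11 back to 13. Lactol 11 would be dehydrated to the configurationally locked (2R,3R)-2,3-epoxide F1 with 2-chloro-1,3-dimethylimidazolinium chloride and Et3N, the closure used to make 1,2-anhydro sugars from lactols with a free neighbouring hydroxyl. Isolated F1 would then undergo a Meinwald rearrangement with methylaluminium bis(4-bromo-2,6-di-tert-butylphenoxide) in CH2Cl2 at −78 °C. This reaction is known to pass the configuration of tetrasubstituted aryl epoxides on to α-quaternary ketones by anti migration, and an epoxide has no ring-opened tautomer.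

Step 7 (union). The Grignard reagent may attack the C-4 ketone or fail to add for steric reasons, or the magnesium alkoxide of 6 may undergo an α-ketol or acyl shift first. The fallback runs from 6 back to 11. The lactone of 6 would be opened with N,O-dimethylhydroxylamine and Me2AlCl to the N-methoxy-N-methylamide F2, in which the ketone is deactivated by the neighbouring phenoxide. Excess 10 would then give the aryl ketone through the stable chelate, and the ketone would close to lactol 11 on work-up.

Step 4 (hydroxylation). Facial discrimination of the planar enolate may be poor. The fallback runs from 4 back to 6. Ketone 4 would be converted with N,N-dimethylformamide dimethyl acetal into tri-O-benzylgenistein F3. F3 would be epoxidised with [N,N'-bis(3,5-di-tert-butylsalicylidene)-1,2-cyclohexanediaminato]manganese chloride of the appropriate handedness and NaOCl, a reaction established for isoflavones, to the (2R,3S)-epoxide F4, which carries the C-3 oxygen on the required face. Acid-catalysed hydration at the acetal carbon would give lactol diol F5, and Ag2CO3 on Celite would oxidise the lactol to lactone 6.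

Further compounds
F1 | step 8 | (2R,3R)-5,7-bis(benzyloxy)-3-[4-(benzyloxy)phenyl]-2,3-epoxy-2-[3,5,7-tris(benzyloxy)-2-(4-benzyloxyphenyl)-4-oxo-4H-chromen-8-yl]chroman-4-one | O=C1c2c(OCc3ccccc3)cc(OCc3ccccc3)cc2O[C@]2(c3c(OCc4ccccc4)cc(OCc4ccccc4)c4c(=O)c(OCc5ccccc5)c(-c5ccc(OCc6ccccc6)cc5)oc34)O[C@]12c1ccc(OCc2ccccc2)cc1
F2 | step 7 | (2R)-3-[2,4-bis(benzyloxy)-6-hydroxyphenyl]-2-[4-(benzyloxy)phenyl]-2-hydroxy-N-methoxy-N-methyl-3-oxopropanamide | CON(C)C(=O)[C@@](O)(c1ccc(OCc2ccccc2)cc1)C(=O)c1c(O)cc(OCc2ccccc2)cc1OCc1ccccc1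
F3 | step 4 | 5,7-bis(benzyloxy)-3-[4-(benzyloxy)phenyl]-4H-chromen-4-one (tri-O-benzylgenistein) | O=c1c(-c2ccc(OCc3ccccc3)cc2)coc2cc(OCc3ccccc3)cc(OCc3ccccc3)c12
F4 | step 4 | (2R,3S)-5,7-bis(benzyloxy)-3-[4-(benzyloxy)phenyl]-2,3-epoxychroman-4-one | O=C1c2c(OCc3ccccc3)cc(OCc3ccccc3)cc2O[C@@H]2O[C@]12c1ccc(OCc2ccccc2)cc1
F5 | step 4 | (3S)-5,7-bis(benzyloxy)-3-[4-(benzyloxy)phenyl]-2,3-dihydroxychroman-4-one (lactol, C-2 epimers) | O=C1c2c(OCc3ccccc3)cc(OCc3ccccc3)cc2OC(O)[C@@]1(O)c1ccc(OCc2ccccc2)cc1
A1 | direct plan | 3,5-bis(benzyloxy)-2-[4-(benzyloxy)phenyl]-7-hydroxy-4H-chromen-4-one (3,5,4'-tri-O-benzylkaempferol) | O=c1c(OCc2ccccc2)c(-c2ccc(OCc3ccccc3)cc2)oc2cc(O)cc(OCc3ccccc3)c12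
A2 | direct plan | 5,7-bis(benzyloxy)-2-(4-oxocyclohexa-2,5-dien-1-ylidene)chromane-3,4-dione | O=C1C=CC(=C2Oc3cc(OCc4ccccc4)cc(OCc4ccccc4)c3C(=O)C2=O)C=C1
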